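(The data come from a simulation from invented constants, noise included.)

The pitfall with a target that is made and destroyed at once is to time its peak by how fast the substrate goes.

common to all: reagent 1.43 M
- green: substrate 0.65 M; run made earlier
- flask: substrate 1.3 M; time 4.0 min

- green (time / s: target / %, substrate / %): 10.0: 5.5, 91.5; 12.0: 6.6, 90.2; 20.0: 9.0, 85.2; 25.0: 10.5, 81.6

(scatter of a reading: 0.3 percentage points)

- the best time, 4.0 min at the latest, for target
- the amount of target, in percent of the substrate charged, at that time
- earliest time at which at least nineteen twentieths of that best amount are there, in min
- latest time at which they still are, in min



Start with the main step. The green run loses substrate with a first-order constant of 0.00813 /s, a clock of 2.05 min. The flask holds the same [reagent], so you may borrow that clock, assuming first order in substrate. The first green reading puts 64.7% of the lost substrate into target, so with nothing further the flask would hold 55.5% of target at 4.0 min.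

Now let target be lost: d[target]/dt = m[substrate] − l[target], in fractions of the charge. The first green stretch and the stretch from the second reading to the last give l = 0.0318 /s and m = 0.00666 /s, rough readings given the scatter. Target's lifetime, 0.524 min, is shorter than the substrate clock. Carry the quotient m/l = 0.209, the standing ratio: the [target]/[substrate] at which making and loss balance, a quasi-steady state. Target peaks on reaching it, which my reckoning puts at 0.960 min with 13.1%.

Last comes reagent use. The flask has 1.10 equivalents against 2.20 in the green run, so its [reagent] falls further and m with it. I would therefore expect a somewhat lower peak. One substrate charge cannot show whether l depends on [substrate].

The forecast says 1.95 min and 17%, open from 1.17 min to 3.65 min: “the yield peaks at about 17%, with about 52% of substrate left, regardless of concentration”. Its time is later than mine.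

The flask gives 12.2% at 1.09 min, open from 0.724 min to 1.62 min.

    substrate + reagent ⇌ target (K = 0.340 /M, k = 0.00450 /M/s)
    substrate + 2 reagent → side product A (k = 0.00140 /M²/s)
    substrate + target → side product B (k = 0.0110 /M/s)

At its best time the flask holds target over substrate at 0.187, beside the standing ratio of 0.209. The flask's peak stays that low in part because target runs back to substrate + reagent: the flask without that reverse step reaches 19.8% instead of 12.2%. In the neighbour charged with 0.57 M of reagent, the ratio scaled by charged [reagent] is 0.0835; substrate at that neighbour's peak lies between the full charge and its final 66.9%, which puts the peak between 5.58% and 8.35%, and its best is 5.78%.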